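**Retrosynthetic overview**
- The last C–C bond joins the left side chain: the primary triflate of a (2R,3R)-epoxy alcohol is coupled with a chiral homoallylic Grignard reagent under copper catalysis.
- The right terminus is made on the chain by SeO2 hydroxylation of the terminal E-methyl group, then copper-catalysed SN2′ methylation (sets the right methyl stereocentre); the head-to-tail bond before it comes from an allylbarium coupling with geranyl chloride.
- Key step: desymmetrising Sharpless mono-epoxidation of the symmetric (2E,6E)-2,7-dimethylocta-2,6-diene-1,8-diol. This forms the only ring (the oxirane) and sets both of its stereocentres.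
- The symmetric diol comes from furan: oxidative dearomatisation to a succinaldehyde equivalent, two-directional Wittig olefination, reduction.
- The Grignard fragment comes from but-2-yne-1,4-diol: anti-carbomagnesiation with a homoprenyl Grignard reagent, then SN2′ methylation of the derived dibromide (sets the left methyl stereocentre).

L is the like,like diastereomer of O,O′-(1,1′-binaphthalene-2,2′-diyl) N,N-bis(1-phenylethyl)phosphoramidite (both antipodes are bought); steps 10 and 13 are each written for whichever antipode gives the S centre.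

**Step 1**
Reactants: 1 furan
Product: 2 2,5-dimethoxy-2,5-dihydrofuran (cis/trans mixture)
Conditions: Br2 (1.0 equiv), MeOH, Na2CO3, −10 °C
Reagents that add atoms: methanol, SMILES CO
Why: Clauson-Kaas oxidative 2,5-dimethoxylation, in which bromine attacks the electron-rich furan and methanol traps both oxocarbenium ions, turning the aromatic ring into a symmetric masked 1,4-dialdehyde.

**Step 2**
Reactants: 2 2,5-dimethoxy-2,5-dihydrofuran
Product: 3 2,5-dimethoxytetrahydrofuran (cis/trans mixture)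
Conditions: H2 (3 atm), Raney Ni, MeOH, 23 °C
Reagents that add atoms: none
Why: Heterogeneous catalytic hydrogenation of the isolated disubstituted double bond, which leaves the two acetal carbons untouched under neutral conditions.

**Step 3**
Reactants: 3 2,5-dimethoxytetrahydrofuran
Product: 5 diethyl (2E,6E)-2,7-dimethylocta-2,6-dienedioate, via succinaldehyde 4 (not isolated)
Conditions: H2O, Amberlyst 15, 75 °C, 1 h; filter; then Ph3P=C(CH3)CO2Et (2.3 equiv), CH2Cl2, 23 °C, 16 h
Reagents that add atoms: ethyl 2-(triphenylphosphoranylidene)propanoate, SMILES CCOC(=O)C(C)=P(c1ccccc1)(c1ccccc1)c1ccccc1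
Why: Acetal hydrolysis followed by a two-directional Wittig olefination, in which the α-methyl stabilised ylide gives each trisubstituted enoate with high E selectivity.

**Step 4**
Reactants: 5 diethyl (2E,6E)-2,7-dimethylocta-2,6-dienedioate
Product: 6 (2E,6E)-2,7-dimethylocta-2,6-diene-1,8-diol
Conditions: i-Bu2AlH (4.5 equiv), CH2Cl2, −78 → 0 °C; aq. potassium sodium tartrate
Reagents that add atoms: none
Why: 1,2-Reduction of both enoate esters by the aluminium hydride, with no conjugate reduction and retention of both E double bonds.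

**Step 5**
Reactants: 6 (2E,6E)-2,7-dimethylocta-2,6-diene-1,8-diol
Product: 7 (2E)-5-[(2R,3R)-3-(hydroxymethyl)-3-methyloxiran-2-yl]-2-methylpent-2-en-1-ol
Conditions: Ti(OiPr)4 (0.2 equiv), D-(−)-diethyl tartrate (0.26 equiv), t-BuOOH (0.9 equiv), 4 Å molecular sieves, CH2Cl2, −25 °C; unreacted 6 recovered and recycled
Reagents that add atoms: tert-butyl hydroperoxide, SMILES CC(C)(C)OO
Why: Sharpless–Katsuki asymmetric epoxidation run as a desymmetrising mono-epoxidation: the two allylic alcohol ends of the symmetric diol are equivalent, so one oxidation gives a single mono-epoxide, and the titanium–D-(−)-tartrate complex delivers oxygen to the olefin face that makes both oxirane carbons R (L-(+)-tartrate gives 2S,3S from E-allylic alcohols).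

**Step 6**
Reactants: 7 (2E)-5-[(2R,3R)-3-(hydroxymethyl)-3-methyloxiran-2-yl]-2-methylpent-2-en-1-ol
Product: 8 {(2R,3R)-3-[(3E)-5-bromo-4-methylpent-3-en-1-yl]-2-methyloxiran-2-yl}methanol
Conditions: N-bromosuccinimide (1.15 equiv), Me2S (1.4 equiv), CH2Cl2, −30 → 0 °C
Reagents that add atoms: N-bromosuccinimide, SMILES O=C1CCC(=O)N1Br
Why: Corey–Kim halogenation, in which only the allylic alkoxysulfonium ion is displaced by bromide (SN2) while the hindered epoxy carbinol is returned on work-up and the neutral conditions spare the oxirane.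

**Step 7**
Reactants: 8 {(2R,3R)-3-[(3E)-5-bromo-4-methylpent-3-en-1-yl]-2-methyloxiran-2-yl}methanol; 9 geranyl chloride, (2E)-1-chloro-3,7-dimethylocta-2,6-diene
Product: 12 {(2R,3R)-2-methyl-3-[(3E,7E)-4,8,12-trimethyltrideca-3,7,11-trien-1-yl]oxiran-2-yl}methanol, via lithium alkoxide 10 (not isolated), via geranylbarium chloride 11 (not isolated)
Conditions: BaI2, Li, biphenyl, THF, 23 °C; then 9, −78 °C (gives 11, 1.3 equiv); 8, MeLi (1.0 equiv), THF, −78 °C (gives 10); mix, −78 °C, 1 h; H2O
Reagents that add atoms: none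
Why: Yamamoto allylbarium cross-coupling, in which the geranylbarium reagent attacks the primary allylic bromide through its α-carbon (SN2, head-to-tail) with retention of both E double bonds, while the lithium alkoxide and the trisubstituted oxirane are inert at −78 °C.

**Step 8**
Reactants: 12 {(2R,3R)-2-methyl-3-[(3E,7E)-4,8,12-trimethyltrideca-3,7,11-trien-1-yl]oxiran-2-yl}methanol
Product: 13 (2E,6E,10E)-13-[(2R,3R)-3-(hydroxymethyl)-3-methyloxiran-2-yl]-2,6,10-trimethyltrideca-2,6,10-trien-1-ol
Conditions: SeO2 (0.3 equiv), t-BuOOH (3 equiv), salicylic acid (0.1 equiv), CH2Cl2, 23 °C, to about 60% conversion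
Reagents that add atoms: tert-butyl hydroperoxide, SMILES CC(C)(C)OO; selenium dioxide (catalytic oxygen carrier), SMILES O=[Se]=O
Why: Catalytic selenium dioxide allylic hydroxylation (ene reaction then [2,3]-sigmatropic shift), which oxidises the terminal isopropylidene group at its E-methyl group in preference to the internal olefins and gives the E-allylic alcohol.

**Step 9**
Reactants: 13 (2E,6E,10E)-13-[(2R,3R)-3-(hydroxymethyl)-3-methyloxiran-2-yl]-2,6,10-trimethyltrideca-2,6,10-trien-1-ol
Product: 14 {(2R,3R)-3-[(3E,7E,11E)-13-chloro-4,8,12-trimethyltrideca-3,7,11-trien-1-yl]-2-methyloxiran-2-yl}methanol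
Conditions: N-chlorosuccinimide (1.15 equiv), Me2S (1.4 equiv), CH2Cl2, −30 → 0 °C
Reagents that add atoms: N-chlorosuccinimide, SMILES O=C1CCC(=O)N1Cl
Why: Corey–Kim chlorination, again selective for the allylic hydroxyl over the epoxy carbinol and without allylic transposition.

**Step 10**
Reactants: 14 {(2R,3R)-3-[(3E,7E,11E)-13-chloro-4,8,12-trimethyltrideca-3,7,11-trien-1-yl]-2-methyloxiran-2-yl}methanol
Product: 16 {(2R,3R)-2-methyl-3-[(3E,7E,11S)-4,8,11,12-tetramethyltrideca-3,7,12-trien-1-yl]oxiran-2-yl}methanol, via bromomagnesium alkoxide 15 (not isolated)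
Conditions: MeMgBr (1.0 equiv), CH2Cl2, −78 °C (gives 15); then CuBr·SMe2 (5 mol%), L (6 mol%; the enantiomer that furnishes 11S), MeMgBr (1.3 equiv, slow addition), −78 °C
Reagents that add atoms: methylmagnesium bromide, SMILES C[Mg]Br
Why: Copper-catalysed asymmetric allylic alkylation (anti SN2′), in which methyl attacks the CH terminus of the 2-methylallyl chloride, the double bond moves to the chain end as the isopropenyl group, and the chiral phosphoramidite selects the olefin face that gives the 11S centre.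

**Step 11**
Reactants: 17 5-bromo-2-methylpent-2-ene; 18 but-2-yne-1,4-diol
Product: 21 (2E)-2-(4-methylpent-3-en-1-yl)but-2-ene-1,4-diol, via homoprenylmagnesium bromide 19 (not isolated), via bromomagnesium butynediolate 20 (not isolated)
Conditions: 17, Mg, THF, 23 °C (gives 19, 3.3 equiv); 18, 0 °C (gives 20); CuI (10 mol%), 23 → 45 °C, 16 h; H2O
Reagents that add atoms: none
Why: Copper-catalysed, alkoxide-directed anti-carbomagnesiation of a propargylic alkoxide, which has no regiochemical issue on the symmetric alkyne and places the two CH2O groups trans (E) after protonation.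

**Step 12**
Reactants: 21 (2E)-2-(4-methylpent-3-en-1-yl)but-2-ene-1,4-diol
Product: 22 (2E)-1,4-dibromo-2-(4-methylpent-3-en-1-yl)but-2-ene
Conditions: N-bromosuccinimide (2.4 equiv), Me2S (2.8 equiv), CH2Cl2, −30 → 0 °C; used at once
Reagents that add atoms: N-bromosuccinimide, SMILES O=C1CCC(=O)N1Br
Why: Twofold Corey–Kim bromination of the two allylic hydroxyls by SN2 displacement, which keeps the E geometry.

**Step 13**
Reactants: 22 (2E)-1,4-dibromo-2-(4-methylpent-3-en-1-yl)but-2-ene
Product: 23 (7S)-8-bromo-2,7-dimethyl-6-methylideneoct-2-ene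
Conditions: CuBr·SMe2 (5 mol%), L (6 mol%; its enantiomer chosen for (S)-23), MeMgBr (1.2 equiv, slow addition), CH2Cl2, −78 °C
Reagents that add atoms: methylmagnesium bromide, SMILES C[Mg]Br
Why: Copper-catalysed asymmetric allylic alkylation (anti SN2′), in which methyl adds to the CH olefin carbon and expels the bromide on the CH2 next to the substituted carbon (attack at the substituted carbon would need a quaternary centre), giving the 1,1-disubstituted olefin and the S centre under ligand control while the remaining, no longer allylic, bromide is kept.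

**Step 14**
Reactants: 16 {(2R,3R)-2-methyl-3-[(3E,7E,11S)-4,8,11,12-tetramethyltrideca-3,7,12-trien-1-yl]oxiran-2-yl}methanol; 23 (7S)-8-bromo-2,7-dimethyl-6-methylideneoct-2-ene
Product: 27 (2R,3R)-2-[(3R)-3,8-dimethyl-4-methylidenenon-7-en-1-yl]-2-methyl-3-[(3E,7E,11S)-4,8,11,12-tetramethyltrideca-3,7,12-trien-1-yl]oxirane (CNP0306316.1), via lithium alkoxide 24 (not isolated), via epoxy triflate 25 (not isolated), via alkylmagnesium bromide 26 (not isolated)
Conditions: 16, n-BuLi (1.0 equiv), Et2O, −78 °C; Tf2O (1.05 equiv), −78 °C, 20 min; then 26 (from 23, Mg, THF, 0 → 23 °C; 2.0 equiv), CuBr (10 mol%), −78 → −20 °C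
Reagents that add atoms: none
Why: Copper-catalysed sp3–sp3 cross-coupling of a primary triflate with a Grignard reagent (Kotsuki-type), in which SN2 displacement at the CH2 carbon is much faster than opening of the trisubstituted oxirane, so none of the four stereocentres is touched.

**Compound list**
1 | furan | c1ccoc1 | starting material
2 | 2,5-dimethoxy-2,5-dihydrofuran (cis/trans mixture) | COC1C=CC(OC)O1 | intermediate
3 | 2,5-dimethoxytetrahydrofuran (cis/trans mixture) | COC1CCC(OC)O1 | intermediate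
4 | succinaldehyde (butanedial) | O=CCCC=O | intermediate
5 | diethyl (2E,6E)-2,7-dimethylocta-2,6-dienedioate | CCOC(=O)/C(C)=C/CC/C=C(\C)C(=O)OCC | intermediate
6 | (2E,6E)-2,7-dimethylocta-2,6-diene-1,8-diol | OC/C(C)=C/CC/C=C(\C)CO | intermediate
7 | (2E)-5-[(2R,3R)-3-(hydroxymethyl)-3-methyloxiran-2-yl]-2-methylpent-2-en-1-ol | OC[C@@]1(C)O[C@@H]1CC/C=C(\C)CO | intermediate
8 | {(2R,3R)-3-[(3E)-5-bromo-4-methylpent-3-en-1-yl]-2-methyloxiran-2-yl}methanol | OC[C@@]1(C)O[C@@H]1CC/C=C(\C)CBr | intermediate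
9 | geranyl chloride, (2E)-1-chloro-3,7-dimethylocta-2,6-diene | ClC/C=C(\C)CCC=C(C)C | starting material
10 | lithium {(2R,3R)-3-[(3E)-5-bromo-4-methylpent-3-en-1-yl]-2-methyloxiran-2-yl}methanolate | [Li+].[O-]C[C@@]1(C)O[C@@H]1CC/C=C(\C)CBr | intermediate
11 | geranylbarium chloride, [(2E)-3,7-dimethylocta-2,6-dien-1-yl]barium chloride | Cl[Ba]C/C=C(\C)CCC=C(C)C | intermediate
12 | {(2R,3R)-2-methyl-3-[(3E,7E)-4,8,12-trimethyltrideca-3,7,11-trien-1-yl]oxiran-2-yl}methanol | OC[C@@]1(C)O[C@@H]1CC/C=C(\C)CC/C=C(\C)CCC=C(C)C | intermediate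
13 | (2E,6E,10E)-13-[(2R,3R)-3-(hydroxymethyl)-3-methyloxiran-2-yl]-2,6,10-trimethyltrideca-2,6,10-trien-1-ol | OC[C@@]1(C)O[C@@H]1CC/C=C(\C)CC/C=C(\C)CC/C=C(\C)CO | intermediate
14 | {(2R,3R)-3-[(3E,7E,11E)-13-chloro-4,8,12-trimethyltrideca-3,7,11-trien-1-yl]-2-methyloxiran-2-yl}methanol | OC[C@@]1(C)O[C@@H]1CC/C=C(\C)CC/C=C(\C)CC/C=C(\C)CCl | intermediate
15 | bromomagnesium alkoxide of 14 | Br[Mg]OC[C@@]1(C)O[C@@H]1CC/C=C(\C)CC/C=C(\C)CC/C=C(\C)CCl | intermediate
16 | {(2R,3R)-2-methyl-3-[(3E,7E,11S)-4,8,11,12-tetramethyltrideca-3,7,12-trien-1-yl]oxiran-2-yl}methanol | OC[C@@]1(C)O[C@@H]1CC/C=C(\C)CC/C=C(\C)CC[C@H](C)C(=C)C | intermediate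
17 | 5-bromo-2-methylpent-2-ene | CC(C)=CCCBr | starting material
18 | but-2-yne-1,4-diol | OCC#CCO | starting material
19 | (4-methylpent-3-en-1-yl)magnesium bromide | CC(C)=CCC[Mg]Br | intermediate
20 | bis(bromomagnesium) but-2-yne-1,4-diolate | Br[Mg]OCC#CCO[Mg]Br | intermediate
21 | (2E)-2-(4-methylpent-3-en-1-yl)but-2-ene-1,4-diol | OC/C(CCC=C(C)C)=C/CO | intermediate
22 | (2E)-1,4-dibromo-2-(4-methylpent-3-en-1-yl)but-2-ene | BrC/C(CCC=C(C)C)=C/CBr | intermediate
23 | (7S)-8-bromo-2,7-dimethyl-6-methylideneoct-2-ene | C=C(CCC=C(C)C)[C@H](C)CBr | intermediate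
24 | lithium alkoxide of 16 | [Li+].[O-]C[C@@]1(C)O[C@@H]1CC/C=C(\C)CC/C=C(\C)CC[C@H](C)C(=C)C | intermediate
25 | {(2R,3R)-2-methyl-3-[(3E,7E,11S)-4,8,11,12-tetramethyltrideca-3,7,12-trien-1-yl]oxiran-2-yl}methyl trifluoromethanesulfonate | FC(F)(F)S(=O)(=O)OC[C@@]1(C)O[C@@H]1CC/C=C(\C)CC/C=C(\C)CC[C@H](C)C(=C)C | intermediate
26 | [(2S)-2,7-dimethyl-3-methylideneoct-6-en-1-yl]magnesium bromide | C=C(CCC=C(C)C)[C@H](C)C[Mg]Br | intermediate
27 | (2R,3R)-2-[(3R)-3,8-dimethyl-4-methylidenenon-7-en-1-yl]-2-methyl-3-[(3E,7E,11S)-4,8,11,12-tetramethyltrideca-3,7,12-trien-1-yl]oxirane | C=C(CCC=C(C)C)[C@H](C)CC[C@@]1(C)O[C@@H]1CC/C=C(\C)CC/C=C(\C)CC[C@H](C)C(=C)C | target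

**Step count**
Total: 14 steps. Longest linear sequence: 11 steps (steps 1–10, then step 14).

**Three steps most likely to fail, each with a fallback**

Step 5. The mono-epoxidation is statistical (at best about half of the diol becomes mono-epoxide per pass), and the diol can bridge titanium centres and slow turnover. The fallback sets out from 4 and comes back at 7; it differentiates the two chain ends by oxidation level instead of by statistics. Succinaldehyde 4, used in excess, is treated with one equivalent of Ph3P=C(CH3)CO2Et to give ethyl (2E)-2-methyl-6-oxohex-2-enoate F1. A second Wittig reaction with Ph3P=C(CH3)CHO gives ethyl (2E,6E)-2,7-dimethyl-8-oxoocta-2,6-dienoate F2. NaBH4 with CeCl3 reduces only the aldehyde to ethyl (2E,6E)-8-hydroxy-2,7-dimethylocta-2,6-dienoate F3. Sharpless epoxidation (Ti(OiPr)4, D-(−)-diethyl tartrate, t-BuOOH) touches only the allylic alcohol olefin and gives ethyl (2E)-5-[(2R,3R)-3-(hydroxymethyl)-3-methyloxiran-2-yl]-2-methylpent-2-enoate F4. Reduction with i-Bu2AlH at −78 °C then gives 7.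

Step 8. The selenium dioxide oxidation is done late, on a polyene with two internal trisubstituted olefins, so site selectivity and over-oxidation to the enal limit the yield. The fallback sets out from 10 and comes back at 16; the right terminus is finished before the fragment coupling, so steps 8–10 are not needed. Geranyl acetate F5 is oxidised (SeO2, t-BuOOH) to (2E,6E)-8-hydroxy-3,7-dimethylocta-2,6-dien-1-yl acetate F6. N-Chlorosuccinimide and Me2S give (2E,6E)-8-chloro-3,7-dimethylocta-2,6-dien-1-yl acetate F7. SN2′ methylation under the step 10 conditions (CuBr·SMe2, L as the enantiomer that furnishes 6S, MeMgBr, −78 °C) gives (2E,6S)-3,6,7-trimethylocta-2,7-dien-1-yl acetate F8. K2CO3 in MeOH gives (2E,6S)-3,6,7-trimethylocta-2,7-dien-1-ol F9, and N-chlorosuccinimide with Me2S gives (2E,6S)-1-chloro-3,6,7-trimethylocta-2,7-diene F10. Zerovalent barium (BaI2, Li, biphenyl) at −78 °C converts F10 into [(2E,6S)-3,6,7-trimethylocta-2,7-dien-1-yl]barium chloride F11, which couples with 10 under the step 7 conditions to give 16 directly.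

Step 13. The SN2′ methylation of a 2-substituted 1,4-dibromobutene may give SN2 product or low enantioselectivity. The fallback sets out from 19 and comes back at 23; it takes the stereocentre from the chiral pool. Commercial methyl (2R)-3-{[tert-butyl(dimethyl)silyl]oxy}-2-methylpropanoate F12 is converted with MeNHOMe·HCl and i-PrMgCl into (2R)-3-{[tert-butyl(dimethyl)silyl]oxy}-N-methoxy-N,2-dimethylpropanamide F13. Grignard reagent 19 adds once to give (2R)-1-{[tert-butyl(dimethyl)silyl]oxy}-2,7-dimethyloct-6-en-3-one F14. Salt-free Wittig methylenation (Ph3PCH3Br, KN(SiMe3)2, THF, −78 → 0 °C) gives tert-butyl{[(2S)-2,7-dimethyl-3-methylideneoct-6-en-1-yl]oxy}dimethylsilane F15. Bu4NF gives (2S)-2,7-dimethyl-3-methylideneoct-6-en-1-ol F16, and CBr4 with PPh3 gives 23.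

**Further compounds**
F1 | step 5 | ethyl (2E)-2-methyl-6-oxohex-2-enoate | CCOC(=O)/C(C)=C/CCC=O
F2 | step 5 | ethyl (2E,6E)-2,7-dimethyl-8-oxoocta-2,6-dienoate | CCOC(=O)/C(C)=C/CC/C=C(\C)C=O
F3 | step 5 | ethyl (2E,6E)-8-hydroxy-2,7-dimethylocta-2,6-dienoate | CCOC(=O)/C(C)=C/CC/C=C(\C)CO
F4 | step 5 | ethyl (2E)-5-[(2R,3R)-3-(hydroxymethyl)-3-methyloxiran-2-yl]-2-methylpent-2-enoate | OC[C@@]1(C)O[C@@H]1CC/C=C(\C)C(=O)OCC
F5 | step 8 | geranyl acetate, (2E)-3,7-dimethylocta-2,6-dien-1-yl acetate | CC(=O)OC/C=C(\C)CCC=C(C)C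
F6 | step 8 | (2E,6E)-8-hydroxy-3,7-dimethylocta-2,6-dien-1-yl acetate | CC(=O)OC/C=C(\C)CC/C=C(\C)CO
F7 | step 8 | (2E,6E)-8-chloro-3,7-dimethylocta-2,6-dien-1-yl acetate | CC(=O)OC/C=C(\C)CC/C=C(\C)CCl
F8 | step 8 | (2E,6S)-3,6,7-trimethylocta-2,7-dien-1-yl acetate | CC(=O)OC/C=C(\C)CC[C@H](C)C(=C)C
F9 | step 8 | (2E,6S)-3,6,7-trimethylocta-2,7-dien-1-ol | OC/C=C(\C)CC[C@H](C)C(=C)C
F10 | step 8 | (2E,6S)-1-chloro-3,6,7-trimethylocta-2,7-diene | ClC/C=C(\C)CC[C@H](C)C(=C)C
F11 | step 8 | [(2E,6S)-3,6,7-trimethylocta-2,7-dien-1-yl]barium chloride | Cl[Ba]C/C=C(\C)CC[C@H](C)C(=C)C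
F12 | step 13 | methyl (2R)-3-{[tert-butyl(dimethyl)silyl]oxy}-2-methylpropanoate | COC(=O)[C@H](C)CO[Si](C)(C)C(C)(C)C
F13 | step 13 | (2R)-3-{[tert-butyl(dimethyl)silyl]oxy}-N-methoxy-N,2-dimethylpropanamide | CON(C)C(=O)[C@H](C)CO[Si](C)(C)C(C)(C)C
F14 | step 13 | (2R)-1-{[tert-butyl(dimethyl)silyl]oxy}-2,7-dimethyloct-6-en-3-one | CC(C)=CCCC(=O)[C@H](C)CO[Si](C)(C)C(C)(C)C
F15 | step 13 | tert-butyl{[(2S)-2,7-dimethyl-3-methylideneoct-6-en-1-yl]oxy}dimethylsilane | C=C(CCC=C(C)C)[C@H](C)CO[Si](C)(C)C(C)(C)C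
F16 | step 13 | (2S)-2,7-dimethyl-3-methylideneoct-6-en-1-ol | C=C(CCC=C(C)C)[C@H](C)CO
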